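**Retrosynthetic overview**
1. Target 24 comes from macrocyclic ester 23 by DIBAL-H reduction. The only ring (14-membered carbocycle) is closed late, by intramolecular Horner–Wadsworth–Emmons olefination at C7=C8 of phosphonate-aldehyde 22.
2. 22 comes from chloro-acetal 19 and triethyl phosphonoacetate (C8–C9 alkylation, then acetal hydrolysis).
3. 19 comes from secondary boronic ester 15 and 2-lithio-6-methylhepta-1,5-diene by Zweifel olefination (C1–C15); the lithium reagent is made by a Shapiro reaction of sulcatone trisylhydrazone.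
4. Key step: 15 comes from the (−)-sparteine-derived α-lithiated carbamate 13 (carbinol carbon C1 used with reversed polarity) and the neryl-type allylboronate 10. A 1,2-metallate rearrangement forms C1–C2 and sets the stereocentre.
5. Carbamate 6 comes from pent-4-yn-1-ol (carboalumination/oxirane fixes E-C11=C12). Boronate 10 comes from neryl acetate (Z-C3=C4 taken from nerol; ozonolysis, Ni borylation).

Assumption: locants C1–C20 number the ring from the stereocentre C1 through C3=C4(Me), C7=C8(C20H2OH) and C11=C12(Me) to C14, C15 is the exocyclic =CH2-bearing carbon, and (−)-sparteine is taken as purchasable.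

**Step 1**
Reactants: 1 pent-4-yn-1-ol
Product: 2 pent-4-yn-1-yl N,N-diisopropylcarbamate
Conditions: NaH, THF, 0 °C; iPr2NCOCl, reflux
Reagents that add atoms: N,N-diisopropylcarbamoyl chloride, CC(C)N(C(C)C)C(Cl)=O
Why: O-carbamoylation of the sodium alkoxide (Hoppe carbamate formation) installs the group that later directs α-lithiation, and NaH does not deprotonate the alkyne C–H.

**Step 2**
Reactants: 2 pent-4-yn-1-yl N,N-diisopropylcarbamate
Product: 5 (4E)-7-hydroxy-4-methylhept-4-en-1-yl N,N-diisopropylcarbamate, via alkenyl(dimethyl)alane 3 (not isolated), via lithium alkenylalanate 4 (not isolated)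
Conditions: Me3Al (3 equiv), Cp2ZrCl2 (20 mol %), CH2Cl2, 0→23 °C; evaporate; hexane/THF, n-BuLi, −78 °C; oxirane, −78→0 °C; aq. NH4Cl
Reagents that add atoms: trimethylaluminium, C[Al](C)C; oxirane, C1CO1
Why: Negishi Zr-catalysed syn-carboalumination puts Me on the internal and Al on the terminal alkyne carbon, and the derived alanate opens oxirane with retention, so the E-trisubstituted C11=C12 olefin is formed stereospecifically while the hindered carbamate tolerates Me3Al at 23 °C and n-BuLi at −78 °C.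

**Step 3**
Reactants: 5 (4E)-7-hydroxy-4-methylhept-4-en-1-yl N,N-diisopropylcarbamate
Product: 6 (4E)-7-chloro-4-methylhept-4-en-1-yl N,N-diisopropylcarbamate
Conditions: PPh3, NCS, CH2Cl2, 0 °C→rt
Reagents that add atoms: N-chlorosuccinimide, O=C1CCC(=O)N1Cl
Why: Appel-type chlorination converts the primary alcohol into the primary chloride by SN2 displacement of the oxyphosphonium group without touching olefin or carbamate.

**Step 4**
Reactants: 7 neryl acetate
Product: 9 (2Z)-6,6-dimethoxy-3-methylhex-2-en-1-yl acetate, via aldehyde 8 (not isolated)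
Conditions: O3 (1.0 equiv), CH2Cl2/MeOH, pyridine (cat.), −78 °C; Me2S, →rt; then HC(OMe)3, PPTS (cat.), rt
Reagents that add atoms: trimethyl orthoformate, COC(OC)OC
Why: ozonolysis with reductive work-up cleaves the electron-rich isopropylidene olefin selectively over the acetate-deactivated allylic olefin, and acid-catalysed acetalisation masks the aldehyde while the Z geometry inherited from nerol is untouched.

**Step 5**
Reactants: 9 (2Z)-6,6-dimethoxy-3-methylhex-2-en-1-yl acetate
Product: 10 2-[(2Z)-6,6-dimethoxy-3-methylhex-2-en-1-yl]-4,4,5,5-tetramethyl-1,3,2-dioxaborolane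
Conditions: B2pin2, Ni(cod)2 (5 mol %), PCy3 (5 mol %), EtOAc, rt
Reagents that add atoms: bis(pinacolato)diboron, CC1(C)OB(OC1(C)C)B1OC(C)(C)C(C)(C)O1
Why: Ni(0)-catalysed Miyaura-type borylation of the allylic acetate goes through a 3,3-disubstituted π-allyl that does not readily exchange syn and anti positions, so boron enters at the primary terminus with retention of the Z olefin.

**Step 6**
Reactants: 11 6-methylhept-5-en-2-one
Product: 12 N'-[(2E)-6-methylhept-5-en-2-ylidene]-2,4,6-triisopropylbenzenesulfonohydrazide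
Conditions: TrisNHNH2, MeOH, HCl (cat.), rt
Reagents that add atoms: 2,4,6-triisopropylbenzenesulfonyl hydrazide, NNS(=O)(=O)c1c(C(C)C)cc(C(C)C)cc1C(C)C
Why: hydrazone condensation of the methyl ketone gives the trisylhydrazone needed for a regioselective Shapiro reaction.

**Step 7**
Reactants: 6 (4E)-7-chloro-4-methylhept-4-en-1-yl N,N-diisopropylcarbamate; 10 2-[(2Z)-6,6-dimethoxy-3-methylhex-2-en-1-yl]-4,4,5,5-tetramethyl-1,3,2-dioxaborolane
Product: 15 2-[(3E,7R,9Z)-1-chloro-13,13-dimethoxy-4,10-dimethyltrideca-3,9-dien-7-yl]-4,4,5,5-tetramethyl-1,3,2-dioxaborolane, via (S)-α-lithiated carbamate 13 (not isolated), via lithium boronate complex 14 (not isolated)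
Conditions: s-BuLi, (−)-sparteine, Et2O, −78 °C, 5 h; 10, −78 °C, 1 h; then reflux, 12 h
Reagents that add atoms: none
Why: Hoppe–Aggarwal lithiation–borylation, in which s-BuLi/(−)-sparteine removes the pro-S α-hydrogen to give a configurationally stable α-oxy carbanion (the normally electrophilic carbinol carbon C1 acting as a nucleophile), boron is captured with retention, and the neryl CH2 then migrates from boron to C1 with inversion while the carbamate leaves, so two carbons that are both electrophilic in their precursors (C–O carbons of 6 and of neryl acetate) are joined and C1 is fixed as drawn, with the er expected to be about 95:5 or better.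

**Step 8**
Reactants: 12 N'-[(2E)-6-methylhept-5-en-2-ylidene]-2,4,6-triisopropylbenzenesulfonohydrazide; 15 2-[(3E,7R,9Z)-1-chloro-13,13-dimethoxy-4,10-dimethyltrideca-3,9-dien-7-yl]-4,4,5,5-tetramethyl-1,3,2-dioxaborolane
Product: 19 (3E,7R,9Z)-1-chloro-13,13-dimethoxy-4,10-dimethyl-7-(6-methylhepta-1,5-dien-2-yl)trideca-3,9-diene, via (6-methylhepta-1,5-dien-2-yl)lithium 16 (not isolated), via lithium alkenylboronate complex 17 (not isolated), via β-iodoalkylboronate 18 (not isolated)
Conditions: 12, n-BuLi (2 equiv), THF, −78→0 °C; 15, −78 °C; I2, THF; NaOMe, MeOH, −78 °C→rt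
Reagents that add atoms: none
Why: the Shapiro reaction deprotonates the hydrazone at CH3 and delivers the 2-lithio-1,5-diene, whose boron-ate complex undergoes Zweifel olefination (iodine-triggered 1,2-migration of the secondary alkyl group with retention, then anti-elimination of boron and iodide), so the 1,1-disubstituted olefin with the whole side chain is attached to C1 without loss of configuration.

**Step 9**
Reactants: 19 (3E,7R,9Z)-1-chloro-13,13-dimethoxy-4,10-dimethyl-7-(6-methylhepta-1,5-dien-2-yl)trideca-3,9-diene; 20 triethyl phosphonoacetate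
Product: 21 ethyl (5E,9R,11Z)-2-(diethoxyphosphoryl)-15,15-dimethoxy-6,12-dimethyl-9-(6-methylhepta-1,5-dien-2-yl)pentadeca-5,11-dienoate (1:1 epimers at C-2)
Conditions: NaH, 20 (3 equiv), THF, 0 °C; then 19, NaI (0.2 equiv), DMSO, 60 °C
Reagents that add atoms: none
Why: SN2 alkylation of the sodium phosphonoacetate carbanion by the primary chloride (iodide-catalysed, Finkelstein activation) forms C8–C9, with excess phosphonate suppressing dialkylation and the new C–P stereocentre being destroyed in step 11.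

**Step 10**
Reactants: 21 ethyl (5E,9R,11Z)-2-(diethoxyphosphoryl)-15,15-dimethoxy-6,12-dimethyl-9-(6-methylhepta-1,5-dien-2-yl)pentadeca-5,11-dienoate
Product: 22 ethyl (5E,9R,11Z)-2-(diethoxyphosphoryl)-6,12-dimethyl-9-(6-methylhepta-1,5-dien-2-yl)-15-oxopentadeca-5,11-dienoate
Conditions: PPTS, acetone/H2O (9:1), 50 °C
Reagents that add atoms: water, O
Why: mild acid-catalysed acetal hydrolysis unmasks the aldehyde without isomerising the olefins or cleaving the esters.

**Step 11**
Reactants: 22 ethyl (5E,9R,11Z)-2-(diethoxyphosphoryl)-6,12-dimethyl-9-(6-methylhepta-1,5-dien-2-yl)-15-oxopentadeca-5,11-dienoate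
Product: 23 ethyl (1E,5Z,8R,11E)-5,11-dimethyl-8-(6-methylhepta-1,5-dien-2-yl)cyclotetradeca-1,5,11-triene-1-carboxylate
Conditions: K2CO3, 18-crown-6, toluene (0.002 M, syringe pump), 65 °C
Reagents that add atoms: none
Why: intramolecular Horner–Wadsworth–Emmons olefination under high dilution closes the 14-membered ring, and the α-alkyl phosphonoacetate gives the thermodynamically preferred E-enoate (ester trans to C6) required at C7=C8.

**Step 12**
Reactants: 23 ethyl (1E,5Z,8R,11E)-5,11-dimethyl-8-(6-methylhepta-1,5-dien-2-yl)cyclotetradeca-1,5,11-triene-1-carboxylate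
Product: 24 [(1E,5Z,8R,11E)-5,11-dimethyl-8-(6-methylhepta-1,5-dien-2-yl)cyclotetradeca-1,5,11-trien-1-yl]methanol (CNP0237384.1)
Conditions: DIBAL-H (2.5 equiv), CH2Cl2, −78 °C; Rochelle salt
Reagents that add atoms: none
Why: DIBAL-H 1,2-reduction of the conjugated ester gives the allylic alcohol and leaves the isolated olefins and the stereocentre untouched.

**Compound list**
1 | pent-4-yn-1-ol | C#CCCCO | starting material
2 | pent-4-yn-1-yl N,N-diisopropylcarbamate | C#CCCCOC(=O)N(C(C)C)C(C)C | intermediate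
3 | [(1E)-5-(diisopropylcarbamoyloxy)-2-methylpent-1-en-1-yl]dimethylaluminium | C[Al](C)/C=C(\C)CCCOC(=O)N(C(C)C)C(C)C | intermediate
4 | lithium butyl[(1E)-5-(diisopropylcarbamoyloxy)-2-methylpent-1-en-1-yl]dimethylaluminate | [Li+].CCCC[Al-](C)(C)/C=C(\C)CCCOC(=O)N(C(C)C)C(C)C | intermediate
5 | (4E)-7-hydroxy-4-methylhept-4-en-1-yl N,N-diisopropylcarbamate | OCC/C=C(\C)CCCOC(=O)N(C(C)C)C(C)C | intermediate
6 | (4E)-7-chloro-4-methylhept-4-en-1-yl N,N-diisopropylcarbamate | ClCC/C=C(\C)CCCOC(=O)N(C(C)C)C(C)C | intermediate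
7 | neryl acetate, (2Z)-3,7-dimethylocta-2,6-dien-1-yl acetate | CC(=O)OC/C=C(/C)CCC=C(C)C | starting material
8 | (2Z)-3-methyl-6-oxohex-2-en-1-yl acetate | CC(=O)OC/C=C(/C)CCC=O | intermediate
9 | (2Z)-6,6-dimethoxy-3-methylhex-2-en-1-yl acetate | CC(=O)OC/C=C(/C)CCC(OC)OC | intermediate
10 | 2-[(2Z)-6,6-dimethoxy-3-methylhex-2-en-1-yl]-4,4,5,5-tetramethyl-1,3,2-dioxaborolane | CC1(C)OB(C/C=C(/C)CCC(OC)OC)OC1(C)C | intermediate
11 | 6-methylhept-5-en-2-one | CC(=O)CCC=C(C)C | starting material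
12 | N'-[(2E)-6-methylhept-5-en-2-ylidene]-2,4,6-triisopropylbenzenesulfonohydrazide | C/C(CCC=C(C)C)=N\NS(=O)(=O)c1c(C(C)C)cc(C(C)C)cc1C(C)C | intermediate
13 | [(1S,4E)-7-chloro-1-lithio-4-methylhept-4-en-1-yl] N,N-diisopropylcarbamate ((−)-sparteine complex) | [Li][C@H](OC(=O)N(C(C)C)C(C)C)CC/C(C)=C/CCCl | intermediate
14 | lithium [(1S,4E)-7-chloro-1-(diisopropylcarbamoyloxy)-4-methylhept-4-en-1-yl][(2Z)-6,6-dimethoxy-3-methylhex-2-en-1-yl](pinacolato)borate | [Li+].CC1(C)O[B-](C/C=C(/C)CCC(OC)OC)([C@H](OC(=O)N(C(C)C)C(C)C)CC/C(C)=C/CCCl)OC1(C)C | intermediate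
15 | 2-[(3E,7R,9Z)-1-chloro-13,13-dimethoxy-4,10-dimethyltrideca-3,9-dien-7-yl]-4,4,5,5-tetramethyl-1,3,2-dioxaborolane | CC1(C)OB([C@H](CC/C(C)=C/CCCl)C/C=C(/C)CCC(OC)OC)OC1(C)C | intermediate
16 | (6-methylhepta-1,5-dien-2-yl)lithium | [Li]C(=C)CCC=C(C)C | intermediate
17 | lithium [(3E,7R,9Z)-1-chloro-13,13-dimethoxy-4,10-dimethyltrideca-3,9-dien-7-yl](6-methylhepta-1,5-dien-2-yl)(pinacolato)borate | [Li+].CC1(C)O[B-](C(=C)CCC=C(C)C)([C@H](CC/C(C)=C/CCCl)C/C=C(/C)CCC(OC)OC)OC1(C)C | intermediate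
18 | β-iodoalkylboronate: the boron-bearing carbon carries CH2I, the 4-methylpent-3-enyl chain and the (R)-C1 group (configuration at the boron-bearing carbon not specified, lost on elimination) | ICC(CCC=C(C)C)(B1OC(C)(C)C(C)(C)O1)[C@H](CC/C(C)=C/CCCl)C/C=C(/C)CCC(OC)OC | intermediate
19 | (3E,7R,9Z)-1-chloro-13,13-dimethoxy-4,10-dimethyl-7-(6-methylhepta-1,5-dien-2-yl)trideca-3,9-diene | C=C(CCC=C(C)C)[C@H](CC/C(C)=C/CCCl)C/C=C(/C)CCC(OC)OC | intermediate
20 | triethyl phosphonoacetate | CCOC(=O)CP(=O)(OCC)OCC | starting material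
21 | ethyl (5E,9R,11Z)-2-(diethoxyphosphoryl)-15,15-dimethoxy-6,12-dimethyl-9-(6-methylhepta-1,5-dien-2-yl)pentadeca-5,11-dienoate (C-2 epimers) | C=C(CCC=C(C)C)[C@H](CC/C(C)=C/CCC(C(=O)OCC)P(=O)(OCC)OCC)C/C=C(/C)CCC(OC)OC | intermediate
22 | ethyl (5E,9R,11Z)-2-(diethoxyphosphoryl)-6,12-dimethyl-9-(6-methylhepta-1,5-dien-2-yl)-15-oxopentadeca-5,11-dienoate (C-2 epimers) | C=C(CCC=C(C)C)[C@H](CC/C(C)=C/CCC(C(=O)OCC)P(=O)(OCC)OCC)C/C=C(/C)CCC=O | intermediate
23 | ethyl (1E,5Z,8R,11E)-5,11-dimethyl-8-(6-methylhepta-1,5-dien-2-yl)cyclotetradeca-1,5,11-triene-1-carboxylate | C=C(CCC=C(C)C)[C@H]1C/C=C(/C)CC/C=C(/C(=O)OCC)CC/C=C(\C)CC1 | intermediate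
24 | [(1E,5Z,8R,11E)-5,11-dimethyl-8-(6-methylhepta-1,5-dien-2-yl)cyclotetradeca-1,5,11-trien-1-yl]methanol | C=C(CCC=C(C)C)[C@H]1C/C=C(/C)CC/C=C(/CO)CC/C=C(\C)CC1 | target

**Totals**
Total step count: 12. Longest linear sequence: 9 steps (1, 2, 3, 7, 8, 9, 10, 11, 12); steps 4–5 and step 6 are side branches.

**Steps most likely to fail, with fallbacks**

Step 7 is the main risk. s-BuLi may eliminate HCl from 6, the boron-ate complex 14 may revert, or the neryl group may migrate with allylic (1,3) transposition. The er should be checked by oxidising an aliquot of 15 to the alcohol. The fallback sets out from 6 and comes back at 15, and it avoids migration of an allyl group altogether. The same lithiated carbamate 13 is trapped with bis[(pinacolato)boryl]methane, and migration of the CH2B(pin) group gives 2,2'-[(2S,5E)-8-chloro-5-methyloct-5-ene-1,2-diyl]bis(4,4,5,5-tetramethyl-1,3,2-dioxaborolane) F1. Separately, Normant carbocupration of propyne with the copper reagent from 3-bromo-1,1-dimethoxypropane (Mg, CuBr·SMe2; syn addition) followed by iodinolysis gives (1Z)-1-iodo-5,5-dimethoxy-2-methylpent-1-ene F2. A chemoselective Suzuki–Miyaura coupling of the primary C–B bond of F1 with F2 (Pd(OAc)2, RuPhos, KOH, THF/H2O, 70 °C) then gives 15, with the Z olefin now coming from the carbocupration instead of from nerol.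

Step 8 is the second risk. The Shapiro dianion may decompose, or the hindered α-substituted alkenyllithium 16 may add poorly to the secondary boronate. The fallback sets out from 15 and comes back at 19, and builds the side chain through a ketone. Zweifel coupling of 15 with 1-ethoxyvinyllithium (an acetyl anion equivalent from ethyl vinyl ether and t-BuLi; then I2, NaOMe) gives (3E,7R,9Z)-1-chloro-7-(1-ethoxyethenyl)-13,13-dimethoxy-4,10-dimethyltrideca-3,9-diene F3. Brief cold dilute acid (0.1 M HCl, THF, 0 °C) cleaves only the enol ether to (3R,5Z)-3-[(3E)-6-chloro-3-methylhex-3-en-1-yl]-9,9-dimethoxy-6-methylnon-5-en-2-one F4. The kinetic enolate of F4 (LDA, −78 °C, deprotonation at CH3) is alkylated with prenyl bromide to (7R,9Z)-7-[(3E)-6-chloro-3-methylhex-3-en-1-yl]-13,13-dimethoxy-2,10-dimethyltrideca-2,9-dien-6-one F5. Salt-free Wittig methylenation of F5 (Ph3P=CH2, THF, 0 °C, to limit epimerisation at C1) returns to 19, at the cost of two extra steps.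

Step 11 is the third risk. The macrocyclisation may oligomerise or give E/Z mixtures at C7=C8. The fallback sets out from 19 and comes back at 23, and closes the ring with a neutral stabilised phosphorane instead of a phosphonate anion. Chloride 19 is treated with NaI and then with ethyl (triphenylphosphoranylidene)acetate (2 equiv, MeCN, 80 °C; C-alkylation and transylidation) to give ethyl (5E,9R,11Z)-15,15-dimethoxy-6,12-dimethyl-9-(6-methylhepta-1,5-dien-2-yl)-2-(triphenyl-λ5-phosphanylidene)pentadeca-5,11-dienoate F6. Aqueous HCl/THF cleaves the acetal and protonates the ylide, giving [(5E,9R,11Z)-1-ethoxy-6,12-dimethyl-9-(6-methylhepta-1,5-dien-2-yl)-1,15-dioxopentadeca-5,11-dien-2-yl]triphenylphosphonium chloride F7. Slow addition of F7 to Et3N in toluene (0.001 M, 80 °C) regenerates ethyl (5E,9R,11Z)-6,12-dimethyl-9-(6-methylhepta-1,5-dien-2-yl)-15-oxo-2-(triphenyl-λ5-phosphanylidene)pentadeca-5,11-dienoate F8, which undergoes an E-selective intramolecular Wittig reaction to 23.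

**Further compounds**
F1 | step 7 | 2,2'-[(2S,5E)-8-chloro-5-methyloct-5-ene-1,2-diyl]bis(4,4,5,5-tetramethyl-1,3,2-dioxaborolane) | CC1(C)OB([C@H](CC/C(C)=C/CCCl)CB2OC(C)(C)C(C)(C)O2)OC1(C)C
F2 | step 7 | (1Z)-1-iodo-5,5-dimethoxy-2-methylpent-1-ene | I/C=C(/C)CCC(OC)OC
F3 | step 8 | (3E,7R,9Z)-1-chloro-7-(1-ethoxyethenyl)-13,13-dimethoxy-4,10-dimethyltrideca-3,9-diene | CCOC(=C)[C@H](CC/C(C)=C/CCCl)C/C=C(/C)CCC(OC)OC
F4 | step 8 | (3R,5Z)-3-[(3E)-6-chloro-3-methylhex-3-en-1-yl]-9,9-dimethoxy-6-methylnon-5-en-2-one | CC(=O)[C@H](CC/C(C)=C/CCCl)C/C=C(/C)CCC(OC)OC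
F5 | step 8 | (7R,9Z)-7-[(3E)-6-chloro-3-methylhex-3-en-1-yl]-13,13-dimethoxy-2,10-dimethyltrideca-2,9-dien-6-one | CC(C)=CCCC(=O)[C@H](CC/C(C)=C/CCCl)C/C=C(/C)CCC(OC)OC
F6 | step 11 | ethyl (5E,9R,11Z)-15,15-dimethoxy-6,12-dimethyl-9-(6-methylhepta-1,5-dien-2-yl)-2-(triphenyl-λ5-phosphanylidene)pentadeca-5,11-dienoate | C=C(CCC=C(C)C)[C@H](CC/C(C)=C/CCC(C(=O)OCC)=P(c1ccccc1)(c1ccccc1)c1ccccc1)C/C=C(/C)CCC(OC)OC
F7 | step 11 | [(5E,9R,11Z)-1-ethoxy-6,12-dimethyl-9-(6-methylhepta-1,5-dien-2-yl)-1,15-dioxopentadeca-5,11-dien-2-yl]triphenylphosphonium chloride | C=C(CCC=C(C)C)[C@H](CC/C(C)=C/CCC(C(=O)OCC)[P+](c1ccccc1)(c1ccccc1)c1ccccc1)C/C=C(/C)CCC=O.[Cl-]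
F8 | step 11 | ethyl (5E,9R,11Z)-6,12-dimethyl-9-(6-methylhepta-1,5-dien-2-yl)-15-oxo-2-(triphenyl-λ5-phosphanylidene)pentadeca-5,11-dienoate | C=C(CCC=C(C)C)[C@H](CC/C(C)=C/CCC(C(=O)OCC)=P(c1ccccc1)(c1ccccc1)c1ccccc1)C/C=C(/C)CCC=O
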